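**Retrosynthetic overview**
1. Numbering: 1-aryl-1,2-dihydronaphthalene with C1 (dimethoxyphenyl ring C), C2 (CH2OH), C3 (CHO), C4 (vinyl CH), and ring A carrying C7-OH and C8-OMe. The feature used is the vicinal C8-OMe/C7-OH pair of ring A next to the C4a–C8a fusion bond: it is read as a 2-methoxy-3-silyloxybutadiene (C8a=C8–C7=C6), and C4a–C5 as the alkyne of an ynone on C4.
2. Endgame: the C3(CHO)=C4 enal comes from the C4 ketone of tetralone 21 (C3 formylation, enol ether, 1,2-reduction, acid transposition); desilylation is last.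
3. Key disconnection: C4a–C8a and C5–C6, by intramolecular Diels–Alder reaction of dienyl ynone 19 followed by DDQ. Rings A and B are formed together in one flask; ring C is carried from the start.
4. Ynone 19 comes from an open chain with C1 and C2 in place: diene by ozonolysis, Horner–Wadsworth–Emmons olefination and enol silylation; ynone from a Weinreb amide.
5. C1 and C2 are set on the (S)-4-benzyloxazolidinone imide of 3,4-dimethoxycinnamic acid by vinyl cuprate addition, then enolate alkylation.

Key step: step 11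

Remark on the chemistry: the primary alcohol is carried as its tert-butyldiphenylsilyl (TBDPS) ether and the dienol/phenol oxygen as its triisopropylsilyl (TIPS) ether, so that both survive the base, DDQ and acid stages; phosphonate 15 is made in step 7 from commercial 14. Target atom numbers (C1–C8a) are used for all intermediates.

**Step 1**
Reactants: 1 3,4-dimethoxycinnamic acid; 2 (S)-4-benzyl-2-oxazolidinone
Product: 4 (4S)-4-benzyl-3-[(E)-3-(3,4-dimethoxyphenyl)prop-2-enoyl]oxazolidin-2-one, via mixed pivalic anhydride 3 (not isolated)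
Conditions: t-BuCOCl, Et3N, THF, −20 °C; then LiCl, 2, −20 °C → rt
Reagents that add atoms: pivaloyl chloride CC(C)(C)C(Cl)=O (its acyl group is held by intermediate 3 only)
Why: N-acylation of the oxazolidinone through the mixed pivalic anhydride (LiCl/Et3N protocol) should occur at the less hindered cinnamoyl carbonyl and leave the (E)-alkene untouched.

**Step 2**
Reactants: 4 N-cinnamoyl imide; 5 vinylmagnesium bromide
Product: 6 (4S)-4-benzyl-3-[(3R)-3-(3,4-dimethoxyphenyl)pent-4-enoyl]oxazolidin-2-one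
Conditions: 5, CuBr·SMe2, THF/Me2S, −78 → −20 °C
Reagents that add atoms: vinylmagnesium bromide C=C[Mg]Br
Why: Copper-mediated conjugate addition to the magnesium-chelated syn-s-cis N-enoyl imide should deliver the vinyl group to the β-carbon on the face away from the benzyl group, which sets C1 (3R in 6, the future 1S center); a minor diastereomer would be removed by crystallization or chromatography.

**Step 3**
Reactants: 6 conjugate adduct; 7 2-bromo-N-methoxy-N-methylacetamide
Product: 9 (4S)-4-benzyl-3-[(2S,3S)-3-(3,4-dimethoxyphenyl)-2-{2-[methoxy(methyl)amino]-2-oxoethyl}pent-4-enoyl]oxazolidin-2-one, via sodium enolate 8 (not isolated)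
Conditions: NaN(SiMe3)2, THF, −78 °C; then 7, −78 → −45 °C
Reagents that add atoms: 2-bromo-N-methoxy-N-methylacetamide CON(C)C(=O)CBr
Why: Evans asymmetric alkylation: the chelated (Z)-sodium enolate 8 should be alkylated (SN2) by the reactive α-bromo amide on the face opposite the benzyl group, which sets C2 under auxiliary control (2S in 9, the future 2R center) in the relationship that becomes trans in ring B.

**Step 4**
Reactants: 9 alkylated imide
Product: 10 (3S,4S)-4-(3,4-dimethoxyphenyl)-3-(hydroxymethyl)-N-methoxy-N-methylhex-5-enamide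
Conditions: LiBH4, THF, 0 °C
Reagents that add atoms: none
Why: Reductive cleavage of the N-acyl oxazolidinone by LiBH4 is much faster than reduction of the Weinreb amide and touches neither stereocenter; because a γ-hydroxy Weinreb amide can lactonize on standing or with acid, the crude alcohol is silylated at once.

**Step 5**
Reactants: 10 hydroxy Weinreb amide
Product: 11 (3S,4S)-3-[(tert-butyldiphenylsilyloxy)methyl]-4-(3,4-dimethoxyphenyl)-N-methoxy-N-methylhex-5-enamide
Conditions: t-BuPh2SiCl, imidazole, DMF, 0 °C → rt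
Reagents that add atoms: tert-butyl(chloro)diphenylsilane CC(C)(C)[Si](Cl)(c1ccccc1)c1ccccc1
Why: Imidazole-assisted silylation of the primary alcohol blocks lactonization and gives an ether that should survive base, hydride, DDQ and the acid of steps 13 and 14.

**Step 6**
Reactants: 11 silyl ether
Product: 13 (3S,4S)-3-[(tert-butyldiphenylsilyloxy)methyl]-4-(3,4-dimethoxyphenyl)-N-methoxy-N-methyl-5-oxopentanamide, via ozonide 12 (not isolated)
Conditions: O3, CH2Cl2, −78 °C (Sudan red 7B end point); then PPh3, −78 °C → rt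
Reagents that add atoms: ozone [O-][O+]=O
Why: Ozonolysis with reductive work-up cleaves the terminal alkene far faster than ozone attacks the dimethoxyarene, and the neutral phosphine work-up with direct use of the crude α-aryl aldehyde should keep C1 from epimerizing.

**Step 7**
Reactants: 14 dimethyl (1-diazo-2-oxopropyl)phosphonate
Product: 15 dimethyl (1-methoxy-2-oxopropyl)phosphonate
Conditions: MeOH, Rh2(OAc)4 (1 mol %), PhH, 80 °C
Reagents that add atoms: methanol CO
Why: O–H insertion of the rhodium carbenoid formed from the diazo phosphonate into methanol is a known way to α-alkoxy phosphonates.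

**Step 8**
Reactants: 13 aldehyde; 15 dimethyl (1-methoxy-2-oxopropyl)phosphonate
Product: 16 (3S,4R,5Z)-3-[(tert-butyldiphenylsilyloxy)methyl]-4-(3,4-dimethoxyphenyl)-N,6-dimethoxy-N-methyl-7-oxooct-5-enamide
Conditions: 15, NaH, THF, 0 °C; then 13, −78 → 0 °C
Reagents that add atoms: dimethyl (1-methoxy-2-oxopropyl)phosphonate CC(=O)C(OC)P(=O)(OC)OC
Why: Horner–Wadsworth–Emmons olefination with the preformed sodium phosphonate (no free base, low temperature) should outrun enolization of the α-aryl aldehyde, and the (Z)-enol ether, with C1 trans to the acetyl group, is expected as the major and thermodynamically preferred isomer (the (E)-isomer would be separated by chromatography).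

**Step 9**
Reactants: 16 α-methoxy enone
Product: 17 (3S,4R,5Z)-3-[(tert-butyldiphenylsilyloxy)methyl]-4-(3,4-dimethoxyphenyl)-N,6-dimethoxy-N-methyl-7-(triisopropylsilyloxy)octa-5,7-dienamide
Conditions: i-Pr3SiOTf, Et3N, CH2Cl2, −78 → 0 °C
Reagents that add atoms: triisopropylsilyl trifluoromethanesulfonate CC(C)[Si](C(C)C)(C(C)C)OS(=O)(=O)C(F)(F)F
Why: Soft enolization (silyl triflate/Et3N) of the methyl ketone gives the cross-conjugated 2-silyloxydiene by deprotonation of the methyl group of the O-silylated ketone, while the less basic Weinreb amide and the C1–H stay untouched.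

**Step 10**
Reactants: 17 dienyl Weinreb amide; 18 ethynylmagnesium bromide
Product: 19 (5S,6R,7Z)-5-[(tert-butyldiphenylsilyloxy)methyl]-6-(3,4-dimethoxyphenyl)-8-methoxy-9-(triisopropylsilyloxy)deca-7,9-dien-1-yn-3-one
Conditions: 18, THF, −20 → 0 °C; inverse quench into cold pH 4 phosphate–citrate buffer/Et2O
Reagents that add atoms: ethynylmagnesium bromide C#C[Mg]Br
Why: Weinreb ketone synthesis: the magnesium chelate of the tetrahedral adduct prevents double addition, the enol ethers do not react with the Grignard reagent, and the mildly acidic inverse quench protonates the liberated N,O-dimethylhydroxylamine before it can add to the ynone.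

**Step 11**
Reactants: 19 dienyl ynone
Product: 21 (3S,4S)-3-[(tert-butyldiphenylsilyloxy)methyl]-4-(3,4-dimethoxyphenyl)-5-methoxy-6-(triisopropylsilyloxy)-3,4-dihydronaphthalen-1(2H)-one, via cyclohexadiene adduct 20 (not isolated)
Conditions: PhMe (0.005 M), BHT (cat.), 80 °C; then DDQ (1.1 equiv), 0 °C → rt
Reagents that add atoms: none
Why: Heating should bring the s-cis 2-methoxy-3-silyloxydiene (C8a=C8–C7=C6) onto the ynone (C4a≡C5) in a normal-electron-demand, probably asynchronous concerted [4+2] cycloaddition in which the nucleophilic diene terminus C6 bonds to the ynone β-carbon C5 and C8a bonds to C4a; the closest known reaction type is the intramolecular Diels–Alder reaction of 2-silyloxydienes with tethered ynones followed by dehydrogenation of the 1,4-cyclohexadiene to the arene. Ring B closes as the tether ring (C1–C2–C3–C4–C4a–C8a, six-membered, through the C4a–C8a bond), and ring A closes as the cycloaddition ring through both new bonds (C4a–C8a and C5–C6). The only new stereocenter, C8a of adduct 20, is not controlled and need not be, because DDQ removes the hydrogens at C8a and C6 (hydride abstraction, then proton loss) and the center becomes aromatic; C1 and C2 are not acidic under these conditions and stay as set. Regiochemistry is fixed by the four-atom tether, so C8-OMe and C7-OSi end up next to the ring fusion without ambiguity, and the (Z)-enol ether geometry, which puts the tether trans to C7, lets the diene reach the s-cis conformation. High dilution and a radical inhibitor should suppress intermolecular reaction of the terminal ynone, and a small excess of DDQ at low temperature should stop at aromatization because the new arene carries the deactivating C4 ketone.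

**Step 12**
Reactants: 21 tetralone
Product: 23 (2Z,3R,4S)-3-[(tert-butyldiphenylsilyloxy)methyl]-4-(3,4-dimethoxyphenyl)-2-(hydroxymethylene)-5-methoxy-6-(triisopropylsilyloxy)-3,4-dihydronaphthalen-1(2H)-one, via lithium enolate 22 (not isolated)
Conditions: LiN(SiMe3)2, THF, −78 °C; then HCO2CH2CF3, −78 → −40 °C
Reagents that add atoms: 2,2,2-trifluoroethyl formate O=COCC(F)(F)F
Why: Crossed Claisen formylation of the kinetic lithium enolate (C3 is the only enolizable position) with the reactive trifluoroethyl formate at −78 °C gives the chelated hydroxymethylene ketone without the alkoxide exposure that would cleave the aryl silyl ether para to the ketone.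

**Step 13**
Reactants: 23 hydroxymethylene ketone
Product: 24 (2E,3R,4S)-3-[(tert-butyldiphenylsilyloxy)methyl]-4-(3,4-dimethoxyphenyl)-2-(isopropoxymethylene)-5-methoxy-6-(triisopropylsilyloxy)-3,4-dihydronaphthalen-1(2H)-one
Conditions: i-PrOH, camphorsulfonic acid (cat.), PhH, reflux, Dean–Stark
Reagents that add atoms: propan-2-ol CC(C)O
Why: Acid-catalyzed enol etherification of the vinylogous acid with azeotropic removal of water puts the isopropoxy group on the former formyl carbon, and both silyl ethers tolerate catalytic acid (the alkene geometry of 24 is of no consequence).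

**Step 14**
Reactants: 24 isopropoxymethylene ketone
Product: 26 (1S,2R)-2-[(tert-butyldiphenylsilyloxy)methyl]-1-(3,4-dimethoxyphenyl)-8-methoxy-7-(triisopropylsilyloxy)-1,2-dihydronaphthalene-3-carbaldehyde, via allylic alcohol 25 (not isolated)
Conditions: i-Bu2AlH, CH2Cl2, −78 °C; then 1 M HCl, THF, 0 °C → rt
Reagents that add atoms: water O
Why: 1,2-Reduction of the vinylogous ester by i-Bu2AlH, then acid hydrolysis of the enol ether with loss of the benzylic C4 hydroxyl (Stork–Danheiser-type carbonyl transposition), gives the C3(CHO)=C4 enal; C2 is not involved and the C4 carbinol center of 25 is lost.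

**Step 15**
Reactants: 26 bis-silyl enal
Product: 27 vitekwangin B
Conditions: Bu4NF, AcOH, THF, 0 °C → rt
Reagents that add atoms: none
Why: Fluoride-mediated cleavage of both silyl ethers, buffered with acetic acid so that no free base can epimerize C2 through the γ-position of the enal, gives the target.

**Compound list**
1 | 3,4-dimethoxycinnamic acid | COc1ccc(/C=C/C(=O)O)cc1OC | starting material
2 | (S)-4-benzyl-2-oxazolidinone | O=C1N[C@@H](Cc2ccccc2)CO1 | starting material
3 | (E)-3-(3,4-dimethoxyphenyl)prop-2-enoic pivalic anhydride | COc1ccc(/C=C/C(=O)OC(=O)C(C)(C)C)cc1OC | intermediate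
4 | (4S)-4-benzyl-3-[(E)-3-(3,4-dimethoxyphenyl)prop-2-enoyl]oxazolidin-2-one | COc1ccc(/C=C/C(=O)N2[C@@H](Cc3ccccc3)COC2=O)cc1OC | intermediate
5 | vinylmagnesium bromide | C=C[Mg]Br | starting material
6 | (4S)-4-benzyl-3-[(3R)-3-(3,4-dimethoxyphenyl)pent-4-enoyl]oxazolidin-2-one | COc1ccc([C@H](CC(=O)N2[C@@H](Cc3ccccc3)COC2=O)C=C)cc1OC | intermediate
7 | 2-bromo-N-methoxy-N-methylacetamide | CON(C)C(=O)CBr | starting material
8 | sodium (Z)-enolate of imide 6 | COc1ccc([C@H](/C=C(\[O-])N2[C@@H](Cc3ccccc3)COC2=O)C=C)cc1OC.[Na+] | intermediate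
9 | (4S)-4-benzyl-3-[(2S,3S)-3-(3,4-dimethoxyphenyl)-2-{2-[methoxy(methyl)amino]-2-oxoethyl}pent-4-enoyl]oxazolidin-2-one | COc1ccc([C@H]([C@@H](C(=O)N2[C@@H](Cc3ccccc3)COC2=O)CC(=O)N(C)OC)C=C)cc1OC | intermediate
10 | (3S,4S)-4-(3,4-dimethoxyphenyl)-3-(hydroxymethyl)-N-methoxy-N-methylhex-5-enamide | COc1ccc([C@H]([C@@H](CO)CC(=O)N(C)OC)C=C)cc1OC | intermediate
11 | (3S,4S)-3-[(tert-butyldiphenylsilyloxy)methyl]-4-(3,4-dimethoxyphenyl)-N-methoxy-N-methylhex-5-enamide | COc1ccc([C@H]([C@@H](CO[Si](c4ccccc4)(c4ccccc4)C(C)(C)C)CC(=O)N(C)OC)C=C)cc1OC | intermediate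
12 | ozonide (1,2,4-trioxolane) of alkene 11, mixture at the ozonide carbon | COc1ccc([C@H]([C@@H](CO[Si](c4ccccc4)(c4ccccc4)C(C)(C)C)CC(=O)N(C)OC)C2OCOO2)cc1OC | intermediate
13 | (3S,4S)-3-[(tert-butyldiphenylsilyloxy)methyl]-4-(3,4-dimethoxyphenyl)-N-methoxy-N-methyl-5-oxopentanamide | COc1ccc([C@H]([C@@H](CO[Si](c4ccccc4)(c4ccccc4)C(C)(C)C)CC(=O)N(C)OC)C=O)cc1OC | intermediate
14 | dimethyl (1-diazo-2-oxopropyl)phosphonate | CC(=O)C(=[N+]=[N-])P(=O)(OC)OC | starting material
15 | dimethyl (1-methoxy-2-oxopropyl)phosphonate (racemic) | CC(=O)C(OC)P(=O)(OC)OC | intermediate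
16 | (3S,4R,5Z)-3-[(tert-butyldiphenylsilyloxy)methyl]-4-(3,4-dimethoxyphenyl)-N,6-dimethoxy-N-methyl-7-oxooct-5-enamide | COc1ccc([C@H]([C@@H](CO[Si](c4ccccc4)(c4ccccc4)C(C)(C)C)CC(=O)N(C)OC)/C=C(OC)/C(C)=O)cc1OC | intermediate
17 | (3S,4R,5Z)-3-[(tert-butyldiphenylsilyloxy)methyl]-4-(3,4-dimethoxyphenyl)-N,6-dimethoxy-N-methyl-7-(triisopropylsilyloxy)octa-5,7-dienamide | COc1ccc([C@H]([C@@H](CO[Si](c4ccccc4)(c4ccccc4)C(C)(C)C)CC(=O)N(C)OC)/C=C(OC)/C(=C)O[Si](C(C)C)(C(C)C)C(C)C)cc1OC | intermediate
18 | ethynylmagnesium bromide | C#C[Mg]Br | starting material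
19 | (5S,6R,7Z)-5-[(tert-butyldiphenylsilyloxy)methyl]-6-(3,4-dimethoxyphenyl)-8-methoxy-9-(triisopropylsilyloxy)deca-7,9-dien-1-yn-3-one | COc1ccc([C@H]([C@@H](CO[Si](c4ccccc4)(c4ccccc4)C(C)(C)C)CC(=O)C#C)/C=C(OC)/C(=C)O[Si](C(C)C)(C(C)C)C(C)C)cc1OC | intermediate
20 | Diels–Alder adduct: 3-[(tert-butyldiphenylsilyloxy)methyl]-4-(3,4-dimethoxyphenyl)-5-methoxy-6-(triisopropylsilyloxy)-3,4,4a,7-tetrahydronaphthalen-1(2H)-one, C1 and C2 as in 19, C8a not defined | COc1ccc([C@H]2C3C(OC)=C(O[Si](C(C)C)(C(C)C)C(C)C)CC=C3C(=O)C[C@@H]2CO[Si](c4ccccc4)(c4ccccc4)C(C)(C)C)cc1OC | intermediate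
21 | (3S,4S)-3-[(tert-butyldiphenylsilyloxy)methyl]-4-(3,4-dimethoxyphenyl)-5-methoxy-6-(triisopropylsilyloxy)-3,4-dihydronaphthalen-1(2H)-one (trans) | COc1ccc([C@H]2c3c(ccc(O[Si](C(C)C)(C(C)C)C(C)C)c3OC)C(=O)C[C@@H]2CO[Si](c4ccccc4)(c4ccccc4)C(C)(C)C)cc1OC | intermediate
22 | lithium enolate of tetralone 21 (C3=C4–O−) | COc1ccc([C@H]2c3c(ccc(O[Si](C(C)C)(C(C)C)C(C)C)c3OC)C([O-])=C[C@@H]2CO[Si](c4ccccc4)(c4ccccc4)C(C)(C)C)cc1OC.[Li+] | intermediate
23 | (2Z,3R,4S)-3-[(tert-butyldiphenylsilyloxy)methyl]-4-(3,4-dimethoxyphenyl)-2-(hydroxymethylene)-5-methoxy-6-(triisopropylsilyloxy)-3,4-dihydronaphthalen-1(2H)-one | COc1ccc([C@H]2c3c(ccc(O[Si](C(C)C)(C(C)C)C(C)C)c3OC)C(=O)/C(=C\O)[C@@H]2CO[Si](c4ccccc4)(c4ccccc4)C(C)(C)C)cc1OC | intermediate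
24 | (2E,3R,4S)-3-[(tert-butyldiphenylsilyloxy)methyl]-4-(3,4-dimethoxyphenyl)-2-(isopropoxymethylene)-5-methoxy-6-(triisopropylsilyloxy)-3,4-dihydronaphthalen-1(2H)-one | COc1ccc([C@H]2c3c(ccc(O[Si](C(C)C)(C(C)C)C(C)C)c3OC)C(=O)/C(=C/OC(C)C)[C@@H]2CO[Si](c4ccccc4)(c4ccccc4)C(C)(C)C)cc1OC | intermediate
25 | (3R,4S)-3-[(tert-butyldiphenylsilyloxy)methyl]-4-(3,4-dimethoxyphenyl)-2-(isopropoxymethylene)-5-methoxy-6-(triisopropylsilyloxy)-1,2,3,4-tetrahydronaphthalen-1-ol, mixture at the carbinol carbon | COc1ccc([C@H]2c3c(ccc(O[Si](C(C)C)(C(C)C)C(C)C)c3OC)C(O)/C(=C/OC(C)C)[C@@H]2CO[Si](c4ccccc4)(c4ccccc4)C(C)(C)C)cc1OC | intermediate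
26 | (1S,2R)-2-[(tert-butyldiphenylsilyloxy)methyl]-1-(3,4-dimethoxyphenyl)-8-methoxy-7-(triisopropylsilyloxy)-1,2-dihydronaphthalene-3-carbaldehyde | COc1ccc([C@H]2c3c(ccc(O[Si](C(C)C)(C(C)C)C(C)C)c3OC)C=C(C=O)[C@@H]2CO[Si](c4ccccc4)(c4ccccc4)C(C)(C)C)cc1OC | intermediate
27 | vitekwangin B, (1S,2R)-1-(3,4-dimethoxyphenyl)-7-hydroxy-2-(hydroxymethyl)-8-methoxy-1,2-dihydronaphthalene-3-carbaldehyde | COc1ccc([C@H]2c3c(ccc(O)c3OC)C=C(C=O)[C@@H]2CO)cc1OC | target

**Step count**
Total: 15 steps. Longest linear sequence: 14 steps (steps 1–6 and 8–15 from acid 1); step 7 is a one-step side branch.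

**Steps most likely to fail**

Step 11 (key step). The terminal ynone may oligomerize or pick up nucleophiles before it meets the diene, the silyl enol ether may hydrolyze so that no diene is left, and DDQ may go on to abstract hydride from the doubly benzylic C1–H. Fallback: set out again from Weinreb amide 17. Lithium (trimethylsilyl)acetylide (THF, −78 → 0 °C) would give the trimethylsilyl ynone F1, which is storable and far less prone to amine addition. Heating F1 in toluene (110–130 °C) would give the C5-silylated cyclohexadiene adduct F2, and DDQ would dehydrogenate it to the 5-trimethylsilyl tetralone F3. Protodesilylation with CF3CO2H in CH2Cl2 (ipso-protonation at C5, para to the C8 methoxy group) then returns to tetralone 21.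

Step 8. The phosphonate anion may enolize the α-aryl aldehyde and so scramble C1, and the olefination may give the (E)-enol ether, whose diene cannot reach the s-cis conformation. Fallback from aldehyde 13: methoxyacetone is converted (Me3SiCl, NaI, Et3N, MeCN) into its enol silane on the methoxylated carbon, (Z)-1-methoxy-2-(trimethylsilyloxy)prop-1-ene F4. Mukaiyama aldol addition of F4 to 13 with BF3·OEt2 in CH2Cl2 at −78 °C (Lewis acidic, no base) would give the β-hydroxy-α-methoxy ketone F5. Mesylation (MeSO2Cl, Et3N) gives the mesylate F6, and elimination with DBU (E1cB through the ketone enolate, thermodynamic control of the alkene geometry) returns to enone 16.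

Step 10. The liberated N,O-dimethylhydroxylamine may add to the new ynone during the quench, or the enol ethers may hydrolyze if the quench is too acidic. Fallback from Weinreb amide 17: i-Bu2AlH (THF, −78 °C) would give the aldehyde F7, ethynylmagnesium bromide (18) the propargylic alcohol F8 (mixture at the carbinol carbon), and MnO2 in CH2Cl2 would oxidize F8 to ynone 19 under neutral conditions with no amine present.

**Further compounds**
F1 | step 11 | (5S,6R,7Z)-5-[(tert-butyldiphenylsilyloxy)methyl]-6-(3,4-dimethoxyphenyl)-8-methoxy-9-(triisopropylsilyloxy)-1-(trimethylsilyl)deca-7,9-dien-1-yn-3-one | COc1ccc([C@H]([C@@H](CO[Si](c4ccccc4)(c4ccccc4)C(C)(C)C)CC(=O)C#C[Si](C)(C)C)/C=C(OC)/C(=C)O[Si](C(C)C)(C(C)C)C(C)C)cc1OC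
F2 | step 11 | C5-trimethylsilyl analogue of cyclohexadiene adduct 20 (C8a not defined) | COc1ccc([C@H]2C3C(OC)=C(O[Si](C(C)C)(C(C)C)C(C)C)CC([Si](C)(C)C)=C3C(=O)C[C@@H]2CO[Si](c4ccccc4)(c4ccccc4)C(C)(C)C)cc1OC
F3 | step 11 | (3S,4S)-3-[(tert-butyldiphenylsilyloxy)methyl]-4-(3,4-dimethoxyphenyl)-5-methoxy-6-(triisopropylsilyloxy)-8-(trimethylsilyl)-3,4-dihydronaphthalen-1(2H)-one | COc1ccc([C@H]2c3c(c([Si](C)(C)C)cc(O[Si](C(C)C)(C(C)C)C(C)C)c3OC)C(=O)C[C@@H]2CO[Si](c4ccccc4)(c4ccccc4)C(C)(C)C)cc1OC
F4 | step 8 | (Z)-1-methoxy-2-(trimethylsilyloxy)prop-1-ene | CO/C=C(/C)O[Si](C)(C)C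
F5 | step 8 | (3S,4S)-3-[(tert-butyldiphenylsilyloxy)methyl]-4-(3,4-dimethoxyphenyl)-5-hydroxy-N,6-dimethoxy-N-methyl-7-oxooctanamide (mixture at C5 and C6) | COc1ccc([C@H]([C@@H](CO[Si](c4ccccc4)(c4ccccc4)C(C)(C)C)CC(=O)N(C)OC)C(O)C(OC)C(C)=O)cc1OC
F6 | step 8 | methanesulfonate of aldol F5 | COc1ccc([C@H]([C@@H](CO[Si](c4ccccc4)(c4ccccc4)C(C)(C)C)CC(=O)N(C)OC)C(OS(C)(=O)=O)C(OC)C(C)=O)cc1OC
F7 | step 10 | (3S,4R,5Z)-3-[(tert-butyldiphenylsilyloxy)methyl]-4-(3,4-dimethoxyphenyl)-6-methoxy-7-(triisopropylsilyloxy)octa-5,7-dienal | COc1ccc([C@H]([C@@H](CO[Si](c4ccccc4)(c4ccccc4)C(C)(C)C)CC=O)/C=C(OC)/C(=C)O[Si](C(C)C)(C(C)C)C(C)C)cc1OC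
F8 | step 10 | (5S,6R,7Z)-5-[(tert-butyldiphenylsilyloxy)methyl]-6-(3,4-dimethoxyphenyl)-8-methoxy-9-(triisopropylsilyloxy)deca-7,9-dien-1-yn-3-ol (mixture at C3) | COc1ccc([C@H]([C@@H](CO[Si](c4ccccc4)(c4ccccc4)C(C)(C)C)CC(O)C#C)/C=C(OC)/C(=C)O[Si](C(C)C)(C(C)C)C(C)C)cc1OC
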